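**Retrosynthetic overview**
1. Target read as methyl 4-hydroxy-3-{[(1R,2S,4aS,8aR)-1,2,4a-trimethyl-5-methylidenedecahydronaphthalen-1-yl]methyl}benzoate: a cis-fused decalin with the three methyls and H-8a on one face and ArCH2 on the other.
2. Last bond: C4a–C5 (ring A, angular methyl and exocyclic methylene together) by an electrochemical cobalt-hydride radical cyclisation of a methylidenecyclohexane onto a pentynyl chain.
3. ArCH2–C1 from a neopentyl aldehyde and an arylboronic acid; the aldehyde is a vinyl group after ozonolysis.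
4. C1 and C8a from (4S)-3,4-dimethylcyclohex-2-en-1-one by vinyl cuprate addition and enolate alkylation, both steered by the C2 methyl; the enone comes from (S)-pulegone in four steps.
5. Ring order: ring B is bought (pulegone), ring A is closed in the last step.

Assumption: (S)-(−)-pulegone, 5-iodopent-1-yne and (2-hydroxy-5-(methoxycarbonyl)phenyl)boronic acid are taken as commercial; C1, C2, C4a, C5, C8a refer to the decahydronaphthalene numbering of the target.

**Step 1**
Reactants: 1 (S)-(−)-pulegone
Product: 2 (5S,6R)-5,6-dimethyl-2-(propan-2-ylidene)cyclohexan-1-one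
Conditions: LiN(iPr)2, THF, −78 °C; MeI, −78 → 0 °C
Reagents that add atoms: iodomethane, CI
Why: Kinetic deprotonation of the enone takes an alpha-prime proton rather than the gamma protons of the isopropylidene group, and the cross-conjugated enolate is methylated (enolate alkylation) mainly anti to the neighbouring methyl; this new centre becomes sp2 in step 2, so its ratio does not matter.

**Step 2**
Reactants: 2 (5S,6R)-5,6-dimethyl-2-(propan-2-ylidene)cyclohexan-1-one
Product: 3 (4S)-2-hydroxy-3,4-dimethylcyclohex-2-en-1-one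
Conditions: O3, CH2Cl2/MeOH, −78 °C; Me2S, −78 °C → rt
Reagents that add atoms: ozone, [O-][O+]=O
Why: Ozonolysis cleaves the tetrasubstituted enone C=C to acetone and a 1,2-dione that rests as its more substituted, conjugated enol (diosphenol), leaving the bought stereocentre untouched.

**Step 3**
Reactants: 3 (4S)-2-hydroxy-3,4-dimethylcyclohex-2-en-1-one
Product: 4 (3S)-2,3-dimethyl-6-oxocyclohex-1-en-1-yl trifluoromethanesulfonate
Conditions: Tf2O, pyridine, CH2Cl2, −78 → 0 °C
Reagents that add atoms: trifluoromethanesulfonic anhydride, O=S(=O)(OS(=O)(=O)C(F)(F)F)C(F)(F)F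
Why: O-sulfonylation of the acidic enol hydroxyl (enol triflate formation) turns the unwanted oxygen into a leaving group.

**Step 4**
Reactants: 4 (3S)-2,3-dimethyl-6-oxocyclohex-1-en-1-yl trifluoromethanesulfonate
Product: 5 (4S)-3,4-dimethylcyclohex-2-en-1-one
Conditions: Pd(OAc)2 (5 mol %), PPh3, HCO2H, n-Bu3N, DMF, 60 °C
Reagents that add atoms: none
Why: Palladium-catalysed formate reduction of a vinyl triflate (oxidative addition to zerovalent palladium, decarboxylation of formate, C–H reductive elimination) gives the beta-methyl enone, and the mild amine does not enolise toward the gamma stereocentre.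

**Step 5**
Reactants: 5 (4S)-3,4-dimethylcyclohex-2-en-1-one; 6 5-iodopent-1-yne
Product: 8 (2R,3R,4S)-3-ethenyl-3,4-dimethyl-2-(pent-4-yn-1-yl)cyclohexan-1-one, via lithium enolate 7 (not isolated)
Conditions: (CH2=CH)2CuLi, Et2O/THF, −78 → −20 °C; then HMPA, 6, −20 °C → rt
Reagents that add atoms: lithium divinylcuprate (CH2=CH)2CuLi, [Li+].C=C[Cu-]C=C
Why: Cuprate conjugate addition puts vinyl on the beta carbon anti to the neighbouring methyl (axial attack), and the regiospecific lithium enolate is then alkylated axially (tandem conjugate addition–enolate alkylation) anti to the now pseudoaxial 3-methyl on the chair with an equatorial 4-methyl, the other chair-like approach being 1,3-diaxial to that methyl, so the chain ends cis to vinyl and trans to both methyls.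

**Step 6**
Reactants: 8 (2R,3R,4S)-3-ethenyl-3,4-dimethyl-2-(pent-4-yn-1-yl)cyclohexan-1-one
Product: 9 (1R,2R,6S)-1,6-dimethyl-3-oxo-2-(pent-4-yn-1-yl)cyclohexane-1-carbaldehyde
Conditions: O3 (1 equiv), CH2Cl2, −78 °C; then Me2S
Reagents that add atoms: ozone, [O-][O+]=O
Why: Ozonolysis with one equivalent of ozone cleaves the vinyl group far faster than the terminal alkyne, and the neutral reductive work-up leaves the ketone and its alpha centre alone.

**Step 7**
Reactants: 9 (1R,2R,6S)-1,6-dimethyl-3-oxo-2-(pent-4-yn-1-yl)cyclohexane-1-carbaldehyde; 10 (2-hydroxy-5-(methoxycarbonyl)phenyl)boronic acid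
Product: 12 methyl 3-{[(1R,2R,6S)-1,6-dimethyl-3-oxo-2-(pent-4-yn-1-yl)cyclohexyl]methyl}-4-hydroxybenzoate, via tosylhydrazone 11 (not isolated)
Conditions: TsNHNH2 (1.0 equiv), 1,4-dioxane, rt; then 10, K2CO3, 110 °C
Reagents that add atoms: none
Why: Barluenga reductive coupling, in which the aldehyde condenses selectively with the hydrazide (the ring ketone is hindered), K2CO3 releases a diazoalkane that adds to the boronic acid, and 1,2-aryl shift followed by protodeboronation gives ArCH2 on the quaternary carbon set in step 5.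

**Step 8**
Reactants: 12 methyl 3-{[(1R,2R,6S)-1,6-dimethyl-3-oxo-2-(pent-4-yn-1-yl)cyclohexyl]methyl}-4-hydroxybenzoate
Product: 13 methyl 3-{[(1R,2S,6S)-1,6-dimethyl-3-methylidene-2-(pent-4-yn-1-yl)cyclohexyl]methyl}-4-hydroxybenzoate
Conditions: Zn, CH2Br2, TiCl4, THF/CH2Cl2, 0 °C → rt
Reagents that add atoms: dibromomethane, BrCBr
Why: Takai–Lombardo methylenation is non-basic, so the hindered, enolisable ketone gives the exocyclic alkene without epimerising the adjacent chain-bearing centre, and ester, phenol and alkyne are tolerated.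

**Step 9**
Reactants: 13 methyl 3-{[(1R,2S,6S)-1,6-dimethyl-3-methylidene-2-(pent-4-yn-1-yl)cyclohexyl]methyl}-4-hydroxybenzoate
Product: 14 methyl 4-hydroxy-3-{[(1R,2S,4aS,8aR)-1,2,4a-trimethyl-5-methylidenedecahydronaphthalen-1-yl]methyl}benzoate
Conditions: CoBr2(DME) (10 mol %), 4,4′-di-tert-butyl-2,2′-bipyridine (12 mol %), Et3N·HCl, n-Bu4NBF4, DMF, Zn anode, carbon cathode, 5 mA, rt
Reagents that add atoms: none
Why: Proposed new method: a cathodically generated trivalent cobalt hydride transfers a hydrogen atom to the 1,1-disubstituted alkene (making the angular methyl and a tertiary radical), the radical closes 6-exo-dig on the unactivated alkyne from the face that carries the axial tether (so ring A is cis-fused and the new methyl is syn to H-8a and to the two older methyls), and the vinyl radical takes a second hydrogen to give the exocyclic methylene; the closest known reactions are cobalt-electrocatalytic HAT hydrofunctionalisations of alkenes and thermal MHAT radical cyclisations onto activated acceptors.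

**Compound list**
1 | (S)-(−)-pulegone, (5S)-5-methyl-2-(propan-2-ylidene)cyclohexan-1-one | C[C@H]1CCC(=C(C)C)C(=O)C1 | starting material
2 | (5S,6R)-5,6-dimethyl-2-(propan-2-ylidene)cyclohexan-1-one | C[C@H]1CCC(=C(C)C)C(=O)[C@@H]1C | intermediate
3 | (4S)-2-hydroxy-3,4-dimethylcyclohex-2-en-1-one (enol form of the 1,2-dione) | C[C@H]1CCC(=O)C(O)=C1C | intermediate
4 | (3S)-2,3-dimethyl-6-oxocyclohex-1-en-1-yl trifluoromethanesulfonate | C[C@H]1CCC(=O)C(OS(=O)(=O)C(F)(F)F)=C1C | intermediate
5 | (4S)-3,4-dimethylcyclohex-2-en-1-one | C[C@H]1CCC(=O)C=C1C | intermediate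
6 | 5-iodopent-1-yne | C#CCCCI | starting material
7 | lithium (3R,4S)-3-ethenyl-3,4-dimethylcyclohex-1-en-1-olate | C[C@H]1CCC(O[Li])=C[C@]1(C)C=C | intermediate
8 | (2R,3R,4S)-3-ethenyl-3,4-dimethyl-2-(pent-4-yn-1-yl)cyclohexan-1-one | C[C@H]1CCC(=O)[C@H](CCCC#C)[C@]1(C)C=C | intermediate
9 | (1R,2R,6S)-1,6-dimethyl-3-oxo-2-(pent-4-yn-1-yl)cyclohexane-1-carbaldehyde | C[C@H]1CCC(=O)[C@H](CCCC#C)[C@]1(C)C=O | intermediate
10 | (2-hydroxy-5-(methoxycarbonyl)phenyl)boronic acid | COC(=O)c1ccc(O)c(c1)B(O)O | starting material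
11 | N'-{(E)-[(1R,2R,6S)-1,6-dimethyl-3-oxo-2-(pent-4-yn-1-yl)cyclohexyl]methylidene}-4-methylbenzenesulfonohydrazide | C[C@H]1CCC(=O)[C@H](CCCC#C)[C@]1(C)/C=N/NS(=O)(=O)c1ccc(C)cc1 | intermediate
12 | methyl 3-{[(1R,2R,6S)-1,6-dimethyl-3-oxo-2-(pent-4-yn-1-yl)cyclohexyl]methyl}-4-hydroxybenzoate | C[C@H]1CCC(=O)[C@H](CCCC#C)[C@]1(C)Cc1cc(C(=O)OC)ccc1O | intermediate
13 | methyl 3-{[(1R,2S,6S)-1,6-dimethyl-3-methylidene-2-(pent-4-yn-1-yl)cyclohexyl]methyl}-4-hydroxybenzoate | C[C@H]1CCC(=C)[C@H](CCCC#C)[C@]1(C)Cc1cc(C(=O)OC)ccc1O | intermediate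
14 | methyl 4-hydroxy-3-{[(1R,2S,4aS,8aR)-1,2,4a-trimethyl-5-methylidenedecahydronaphthalen-1-yl]methyl}benzoate | C=C1CCC[C@@H]2[C@](C)(Cc3cc(C(=O)OC)ccc3O)[C@@H](C)CC[C@]12C | target

**Totals**
Total step count: 9. Longest linear sequence: 9 steps (1 → 14).

**Steps most likely to fail**

Step 9 (the proposed electrochemical cyclisation). The tertiary radical may be reduced, may lose a beta hydrogen (alkene isomerisation, which toward the chain-bearing carbon would also scramble that centre) or may add to the arene before it closes on the unactivated alkyne. The fallback uses known chemistry, sets out from 13 and comes back at 14. Markovnikov hydroiodination of the terminal alkyne with B-iodo-9-BBN, then acetic acid, gives the vinyl iodide methyl 3-{[(1R,2S,6S)-2-(4-iodopent-4-en-1-yl)-1,6-dimethyl-3-methylidenecyclohexyl]methyl}-4-hydroxybenzoate F4. An intramolecular reductive Heck reaction (Pd(OAc)2, PPh3, HCO2Na, DMF, 80 °C) then closes ring A 6-exo onto the 1,1-disubstituted alkene; the neopentyl alkylpalladium has no beta hydrogen and is reduced by formate to the angular methyl, with the same cis fusion.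

Step 5 (one-pot alkylation). A hindered enolate next to a quaternary carbon and an unactivated primary iodide may give low conversion or proton transfer. The fallback sets out from 5 and comes back at 8. After the same cuprate addition, enolate 7 is transmetalated with ZnCl2 and trapped with pent-4-ynal (aldol, same facial preference) to give (2S,3R,4S)-3-ethenyl-2-(1-hydroxypent-4-yn-1-yl)-3,4-dimethylcyclohexan-1-one F1. 1,1′-Thiocarbonyldiimidazole converts it into O-[1-((1S,2R,3S)-2-ethenyl-2,3-dimethyl-6-oxocyclohexyl)pent-4-yn-1-yl] 1H-imidazole-1-carbothioate F2, and Barton–McCombie deoxygenation with (Me3Si)3SiH/AIBN removes the side-chain oxygen to give 8.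

Step 7 (Barluenga coupling). The neopentyl hydrazone is hindered, protodeboronation next to the ortho hydroxyl may be slow, and hot K2CO3 could epimerise the ketone alpha centre, whose desired axial configuration is probably not the thermodynamic one. The fallback sets out from 9 and comes back at 12. Neutral [Rh(OH)(cod)]2-catalysed addition of boronic acid 10 to the aldehyde (dioxane/water, 60 °C) gives methyl 3-{[(1R,2R,6S)-1,6-dimethyl-3-oxo-2-(pent-4-yn-1-yl)cyclohexyl](hydroxy)methyl}-4-hydroxybenzoate F3. Ionic deoxygenation with Et3SiH/CF3CO2H at 0 °C, through the ortho-hydroxybenzyl cation, then gives 12.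

**Further compounds**
F1 | step 5 | (2S,3R,4S)-3-ethenyl-2-(1-hydroxypent-4-yn-1-yl)-3,4-dimethylcyclohexan-1-one | C[C@H]1CCC(=O)[C@H](C(O)CCC#C)[C@]1(C)C=C
F2 | step 5 | O-[1-((1S,2R,3S)-2-ethenyl-2,3-dimethyl-6-oxocyclohexyl)pent-4-yn-1-yl] 1H-imidazole-1-carbothioate | C[C@H]1CCC(=O)[C@H](C(OC(=S)n2ccnc2)CCC#C)[C@]1(C)C=C
F3 | step 7 | methyl 3-{[(1R,2R,6S)-1,6-dimethyl-3-oxo-2-(pent-4-yn-1-yl)cyclohexyl](hydroxy)methyl}-4-hydroxybenzoate | C[C@H]1CCC(=O)[C@H](CCCC#C)[C@]1(C)C(O)c1cc(C(=O)OC)ccc1O
F4 | step 9 | methyl 3-{[(1R,2S,6S)-2-(4-iodopent-4-en-1-yl)-1,6-dimethyl-3-methylidenecyclohexyl]methyl}-4-hydroxybenzoate | C[C@H]1CCC(=C)[C@H](CCCC(I)=C)[C@]1(C)Cc1cc(C(=O)OC)ccc1O
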